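**Plan**
- Numbering: decalin C1–C10 (C4 = CMe2, C5 = carbinol, C8 = CHMe, C9 = quaternary, C10 = ring-fusion CH); C11 = benzylic CH2; Ar = 2,3,5,6-tetramethoxyphenyl; β = the face of ring B that carries O-5.
- Enabling feature: in ring B the C5 oxygen and the C8 methyl carbon are 1,4-cis. O–C5 and C8–C are therefore the two ends of the O–C(=O) bridge of a 2-pyrone [4+2] adduct, and ring B is the cyclohexene of a 2-oxabicyclo[2.2.2]octenone.
- Retrosynthesis: hydroxyquinone ⇒ tetramethoxyarene; C8 methyl ⇒ lactone carbonyl; then C8–C9 and C5–C10 are cut together (retro-[4+2]) to an achiral 6-(tert-alkyl)-2-pyrone carrying a (Z)-trisubstituted alkene four carbons down the chain. A 3-CO2Me group on the pyrone is a helper for activation and two-point catalyst binding; it is excised later by radical decarboxylation.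
- Forward: the chain is joined linearly (C4 by nitrile allylation, C1–C10 by B-alkyl Suzuki coupling, C11–aryl by arylcopper allylation, pyrone by annulation of a methyl ketone). Rings A and B form together in step 8, and the quinone is unveiled last.
- Stereochemistry: C9/C10 from the Z alkene (suprafacial addition), C5/C8 from the lactone bridge, the trans ring fusion from the exo tether, the absolute configuration from a chiral bis(oxazoline)–Cu(OTf)2 catalyst. No later step touches a stereocentre.

Key step: step 8

Assumption: the sense of induction of (S,S)-t-Bu-BOX [2,2′-(propane-2,2-diyl)bis((4S)-4-tert-butyl-4,5-dihydrooxazole)] is taken by analogy with intermolecular cases; should it favour the mirror-image adduct, the (R,R)-ligand is used with no other change.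

**Step 1**
Reactants: 1 isobutyronitrile; 2 allyl bromide
Product: 3 2,2-dimethylpent-4-enenitrile
Conditions: LiN(i-Pr)2, THF, −78 °C; then 2, −78 °C → rt
Reagents that add atoms: none
Why: α-Alkylation of the lithiated nitrile with the allylic bromide should set the gem-dimethyl quaternary carbon C4 in a standard nitrile alkylation.

**Step 2**
Reactants: 4 propargyl alcohol
Product: 6 (Z)-3-iodo-2-methylprop-2-en-1-ol, via alkenylmagnesium alkoxide 5 (not isolated)
Conditions: MeMgBr (2.5 equiv), CuI (10 mol %), THF, −10 °C → rt; then I2, −78 → 0 °C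
Reagents that add atoms: methylmagnesium bromide C[Mg]Br; iodine II
Why: Copper-catalysed anti-carbomagnesiation of the propargylic alkoxide delivers methyl to the internal carbon through a five-membered magnesium chelate, so iodinolysis should place iodine cis to CH2OH and thereby fix the Z geometry of the future C9=C10 alkene.

**Step 3**
Reactants: 3 2,2-dimethylpent-4-enenitrile; 6 (Z)-3-iodo-2-methylprop-2-en-1-ol
Product: 8 (Z)-8-hydroxy-2,2,7-trimethyloct-6-enenitrile, via alkylborane 7 (not isolated)
Conditions: 3, 9-BBN, THF, rt; then 6, Pd(dppf)Cl2 (5 mol %), AsPh3, Cs2CO3, DMF/THF/H2O, rt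
Reagents that add atoms: none
Why: Anti-Markovnikov hydroboration of the terminal alkene followed by B-alkyl Suzuki–Miyaura coupling should join C1 to C10 with retention of the alkenyl iodide geometry, the nitrile and the free allylic alcohol being tolerated.

**Step 4**
Reactants: 8 (Z)-8-hydroxy-2,2,7-trimethyloct-6-enenitrile
Product: 9 (Z)-8-bromo-2,2,7-trimethyloct-6-enenitrile
Conditions: CBr4, PPh3, CH2Cl2, 0 °C
Reagents that add atoms: carbon tetrabromide BrC(Br)(Br)Br
Why: Appel bromination displaces the primary oxyphosphonium ion by SN2 at 0 °C, which should leave the Z alkene untouched.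

**Step 5**
Reactants: 10 1,2,4,5-tetramethoxybenzene; 9 (Z)-8-bromo-2,2,7-trimethyloct-6-enenitrile
Product: 13 (Z)-2,2,7-trimethyl-8-(2,3,5,6-tetramethoxyphenyl)oct-6-enenitrile, via aryllithium 11 (not isolated), via arylcopper 12 (not isolated)
Conditions: 10, n-BuLi, TMEDA, THF, 0 °C; CuBr·SMe2, −40 °C; then 9, −40 °C → rt
Reagents that add atoms: none
Why: Directed ortho-lithiation between two methoxy groups and transmetalation to copper give an arylcopper that should displace the primary allylic bromide at the α carbon with retention of the Z geometry (the standard prenylation of polymethoxyarenes) without adding to the hindered nitrile.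

**Step 6**
Reactants: 13 (Z)-2,2,7-trimethyl-8-(2,3,5,6-tetramethoxyphenyl)oct-6-enenitrile
Product: 15 (Z)-3,3,8-trimethyl-9-(2,3,5,6-tetramethoxyphenyl)non-7-en-2-one, via lithium ketimide 14 (not isolated)
Conditions: MeLi, Et2O, 0 °C → rt; then 1 M aq. HCl, THF, rt
Reagents that add atoms: methyllithium [Li]C; water O
Why: Methyllithium adds once to the tertiary nitrile to give an N-lithio ketimine that cannot react further and is hydrolysed by dilute acid to the methyl ketone, whose only enolisable position is the methyl group.

**Step 7**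
Reactants: 15 (Z)-3,3,8-trimethyl-9-(2,3,5,6-tetramethoxyphenyl)non-7-en-2-one; 16 dimethyl 2-(methoxymethylene)malonate
Product: 18 methyl 6-[(6Z)-2,7-dimethyl-8-(2,3,5,6-tetramethoxyphenyl)oct-6-en-2-yl]-2-oxo-2H-pyran-3-carboxylate, via alkylidenemalonate 17 (not isolated)
Conditions: LiN(i-Pr)2, THF, −78 °C; then 16, −78 °C → rt; AcOH quench
Reagents that add atoms: none
Why: The kinetic lithium enolate of the methyl ketone should add to the alkoxymethylenemalonate with loss of methoxide, and the resulting dienolate closes through oxygen onto the cis ester (addition–elimination then lactonisation, the standard annulation to 3-carbomethoxy-2-pyrones), placing the tert-alkyl group at pyrone C6.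

**Step 8**
Reactants: 18 methyl 6-[(6Z)-2,7-dimethyl-8-(2,3,5,6-tetramethoxyphenyl)oct-6-en-2-yl]-2-oxo-2H-pyran-3-carboxylate
Product: 19 tricyclic lactone ester (ring B = cyclohex-6-ene bridged on the β face by O–C(=O) from O-5 to C8; 8-CO2Me; 9α-CH3; 9β-CH2Ar; 10α-H; trans-fused 4,4-dimethyl ring A)
Conditions: Cu(OTf)2 (10 mol %), (S,S)-t-Bu-BOX (11 mol %), 4 Å molecular sieves, CH2Cl2 (0.01 M), 0 °C → rt
Reagents that add atoms: none
Why: Proposed new method: two-point chelation of the lactone and ester carbonyls of 18 by Cu(OTf)2–bis(oxazoline) (divalent copper) lowers the pyrone LUMO so that the tethered, unactivated trisubstituted alkene adds across pyrone C6 and C3 in an asynchronous inverse-electron-demand [4+2] cycloaddition, in which the less substituted alkene carbon C10 attacks the electrophilic pyrone C6 (future C5) and the cation-stabilising C9 then bonds to the malonate-like pyrone C3 (future C8); the closest known reaction types are the bis(oxazoline)–copper-catalysed inverse-demand Diels–Alder reaction of 3-carboalkoxy-2-pyrones with electron-rich alkenes, the Lewis-acid- and pressure-promoted addition of unactivated alkenes to the same pyrones, and the thermal intramolecular Diels–Alder reaction of 6-tethered 2-pyrones with trisubstituted alkenes. Ring A closes through the four-carbon tether C1–C4 in a chair-like six-membered array (fused mode, tether on the diene terminus, assisted by the gem-dimethyl group), and ring B closes as the cyclohexene of the 2-oxabicyclo[2.2.2]oct-5-en-3-one. C5 and C8 are held cis by the O–C(=O) bridge that the pyrone brings with it, and at C9/C10 the methyl group ends cis to H-10 and the benzyl group cis to C1 because the Z alkene adds suprafacially. The trans ring fusion (H-10 anti to O-5) requires the exo orientation of the tether, which the substrate should secure because the chair that keeps C9 equatorial then places C1 and the benzyl group under the hydrogen-free pyrone O1–C2 flank and only H-10 and the methyl group under the pyrone C4–H/C5–H flank. The absolute configuration comes from the ligand, whose tert-butyl group blocks one face of the chelated pyrone. The regiochemistry is fixed by the tether and matched electronically, and operation at or below room temperature keeps the CO2 bridge from being extruded.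

**Step 9**
Reactants: 19 tricyclic lactone ester
Product: 20 6,7-dihydro lactone ester (configuration as in 19)
Conditions: H2 (1 atm), Pd/C (10 %), EtOAc, rt
Reagents that add atoms: none
Why: Heterogeneous hydrogenation should saturate the strained disubstituted alkene of the bicyclo[2.2.2]octene, which removes the allylic character of the C5–O bond before the later reductions and creates no stereocentre.

**Step 10**
Reactants: 20 6,7-dihydro lactone ester
Product: 21 lactone acid (8-CO2H; otherwise as 20)
Conditions: LiI, pyridine, reflux; then 1 M aq. HCl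
Reagents that add atoms: none
Why: Iodide dealkylates the methyl ester by SN2 attack at the methyl carbon, a process indifferent to the congestion at the acyl carbon, while the tert-alkyl C–O bond of the lactone is inert and the bridgehead position blocks thermal decarboxylation of the malonic half-acid.

**Step 11**
Reactants: 21 lactone acid
Product: 24 bridged lactone with bridgehead H at C8 (O-5 to C8 carbonyl bridge on the β face; 9α-CH3; 9β-CH2Ar; 10α-H), via acid chloride 22 (not isolated), via thiohydroxamate ester 23 (not isolated)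
Conditions: (COCl)2, DMF (cat.), CH2Cl2, 0 °C → rt; then sodium 2-mercaptopyridine N-oxide, DMAP (cat.), t-BuSH, PhMe, tungsten lamp, rt → 80 °C
Reagents that add atoms: none
Why: Barton reductive decarboxylation should fragment the thiohydroxamate ester to a bridgehead radical at C8 (bridgehead radicals form readily, unlike bridgehead enolates) that abstracts hydrogen from the thiol, and the configuration at C8 stays fixed because the remaining carbonyl carbon is the one tied to O-5.

**Step 12**
Reactants: 24 bridged lactone
Product: 25 diol (5β-OH; 8β-CH2OH; 9α-CH3; 9β-CH2Ar; 10α-H; trans-decalin)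
Conditions: LiAlH4, THF, 0 °C → rt; H2O work-up
Reagents that add atoms: none
Why: Hydride reduction of the bridged lactone should release the tertiary C5 alcohol and a primary hydroxymethyl group on C8 that are necessarily cis, so C8 carries its one-carbon substituent on the β face.

**Step 13**
Reactants: 25 diol
Product: 26 iodide (8β-CH2I; otherwise as 25)
Conditions: I2, PPh3, imidazole, PhMe/MeCN, rt
Reagents that add atoms: iodine II
Why: Garegg–Samuelsson iodination (an Appel-type SN2 reaction) should be selective for the primary alcohol because the tertiary alcohol is too hindered to form the oxyphosphonium ion.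

**Step 14**
Reactants: 26 iodide
Product: 27 (1S,2S,4aR,8aS)-1,2,5,5-tetramethyl-1-[(2,3,5,6-tetramethoxyphenyl)methyl]octahydronaphthalen-4a(2H)-ol
Conditions: H2 (1 atm), Pd/C (10 %), Et3N, MeOH, rt
Reagents that add atoms: none
Why: Hydrogenolysis of the primary C–I bond over palladium with an amine base should turn CH2I into the C8 methyl group under neutral, non-epimerising conditions.

**Step 15**
Reactants: 27 tetramethoxyaryl decalinol
Product: 28 3-{[(1S,2S,4aR,8aS)-4a-hydroxy-1,2,5,5-tetramethyldecahydronaphthalen-1-yl]methyl}-2,5-dimethoxycyclohexa-2,5-diene-1,4-dione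
Conditions: (NH4)2Ce(NO3)6, MeCN/H2O, 0 °C
Reagents that add atoms: water O
Why: Oxidative demethylation of a para-dimethoxy pair by the cerium ammonium nitrate should give the 2,5-dimethoxy-1,4-benzoquinone (the two para pairs are equivalent by the symmetry of the arene), the carbonyl oxygens coming from water.

**Step 16**
Reactants: 28 dimethoxyquinone
Product: 29 2-hydroxy-3-{[(1S,2S,4aR,8aS)-4a-hydroxy-1,2,5,5-tetramethyldecahydronaphthalen-1-yl]methyl}-5-methoxycyclohexa-2,5-diene-1,4-dione (target)
Conditions: KOH, MeOH/H2O, rt; then dilute HCl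
Reagents that add atoms: potassium hydroxide [K+].[OH-]
Why: Hydroxide should undergo addition–elimination at the vinylogous ester flanked by the alkyl group, whose methoxy group is twisted out of conjugation and so the more electrophilic, a selectivity established for 3-alkyl-2,5-dimethoxy-1,4-benzoquinones.

**Compound list**
1 | isobutyronitrile | CC(C)C#N | starting material
2 | allyl bromide | C=CCBr | starting material
3 | 2,2-dimethylpent-4-enenitrile | C=CCC(C)(C)C#N | intermediate
4 | propargyl alcohol | C#CCO | starting material
5 | bromomagnesium (Z)-3-(bromomagnesio)-2-methylprop-2-en-1-olate | Br[Mg]/C=C(/C)CO[Mg]Br | intermediate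
6 | (Z)-3-iodo-2-methylprop-2-en-1-ol | I/C=C(/C)CO | intermediate
7 | 9-(4-cyano-4-methylpentyl)-9-borabicyclo[3.3.1]nonane | N#CC(C)(C)CCCB1C2CCCC1CCC2 | intermediate
8 | (Z)-8-hydroxy-2,2,7-trimethyloct-6-enenitrile | N#CC(C)(C)CCC/C=C(/C)CO | intermediate
9 | (Z)-8-bromo-2,2,7-trimethyloct-6-enenitrile | N#CC(C)(C)CCC/C=C(/C)CBr | intermediate
10 | 1,2,4,5-tetramethoxybenzene | COc1cc(OC)c(OC)cc1OC | starting material
11 | 2,3,5,6-tetramethoxyphenyllithium | [Li]c1c(OC)c(OC)cc(OC)c1OC | intermediate
12 | 2,3,5,6-tetramethoxyphenylcopper | [Cu]c1c(OC)c(OC)cc(OC)c1OC | intermediate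
13 | (Z)-2,2,7-trimethyl-8-(2,3,5,6-tetramethoxyphenyl)oct-6-enenitrile | N#CC(C)(C)CCC/C=C(/C)Cc1c(OC)c(OC)cc(OC)c1OC | intermediate
14 | N-lithio ketimine of 15 | [Li]N=C(C)C(C)(C)CCC/C=C(/C)Cc1c(OC)c(OC)cc(OC)c1OC | intermediate
15 | (Z)-3,3,8-trimethyl-9-(2,3,5,6-tetramethoxyphenyl)non-7-en-2-one | CC(=O)C(C)(C)CCC/C=C(/C)Cc1c(OC)c(OC)cc(OC)c1OC | intermediate
16 | dimethyl 2-(methoxymethylene)malonate | COC=C(C(=O)OC)C(=O)OC | starting material
17 | dimethyl 2-[(8Z)-4,4,9-trimethyl-3-oxo-10-(2,3,5,6-tetramethoxyphenyl)dec-8-en-1-ylidene]malonate | COC(=O)C(=CCC(=O)C(C)(C)CCC/C=C(/C)Cc1c(OC)c(OC)cc(OC)c1OC)C(=O)OC | intermediate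
18 | methyl 6-[(6Z)-2,7-dimethyl-8-(2,3,5,6-tetramethoxyphenyl)oct-6-en-2-yl]-2-oxo-2H-pyran-3-carboxylate | COC(=O)C1=CC=C(OC1=O)C(C)(C)CCC/C=C(/C)Cc1c(OC)c(OC)cc(OC)c1OC | intermediate
19 | tricyclic lactone ester: Δ6; β-face O–C(=O) bridge from O-5 to C8; 8-CO2Me; 9α-CH3; 9β-CH2Ar; 10α-H | COc1cc(OC)c(OC)c(C[C@@]2(C)[C@@]5(C(=O)OC)C(=O)O[C@]3(C=C5)[C@H]2CCCC3(C)C)c1OC | intermediate
20 | 6,7-dihydro derivative of 19 | COc1cc(OC)c(OC)c(C[C@@]2(C)[C@@]5(C(=O)OC)C(=O)O[C@]3(CC5)[C@H]2CCCC3(C)C)c1OC | intermediate
21 | lactone acid (8-CO2H) | COc1cc(OC)c(OC)c(C[C@@]2(C)[C@@]5(C(=O)O)C(=O)O[C@]3(CC5)[C@H]2CCCC3(C)C)c1OC | intermediate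
22 | lactone acid chloride (8-COCl) | COc1cc(OC)c(OC)c(C[C@@]2(C)[C@@]5(C(=O)Cl)C(=O)O[C@]3(CC5)[C@H]2CCCC3(C)C)c1OC | intermediate
23 | 2-thioxopyridin-1(2H)-yl ester of 21 | COc1cc(OC)c(OC)c(C[C@@]2(C)[C@@]5(C(=O)ON6C=CC=CC6=S)C(=O)O[C@]3(CC5)[C@H]2CCCC3(C)C)c1OC | intermediate
24 | bridged lactone with H at C8: β-face O–C(=O) bridge from O-5 to C8; 9α-CH3; 9β-CH2Ar; 10α-H | COc1cc(OC)c(OC)c(C[C@@]2(C)[C@H]5C(=O)O[C@]3(CC5)[C@H]2CCCC3(C)C)c1OC | intermediate
25 | diol: 5β-OH; 8β-CH2OH; 9α-CH3; 9β-CH2Ar; 10α-H | COc1cc(OC)c(OC)c(C[C@@]2(C)[C@@H](CO)CC[C@@]3(O)[C@H]2CCCC3(C)C)c1OC | intermediate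
26 | iodide: 5β-OH; 8β-CH2I; 9α-CH3; 9β-CH2Ar; 10α-H | COc1cc(OC)c(OC)c(C[C@@]2(C)[C@@H](CI)CC[C@@]3(O)[C@H]2CCCC3(C)C)c1OC | intermediate
27 | (1S,2S,4aR,8aS)-1,2,5,5-tetramethyl-1-[(2,3,5,6-tetramethoxyphenyl)methyl]octahydronaphthalen-4a(2H)-ol | COc1cc(OC)c(OC)c(C[C@@]2(C)[C@@H](C)CC[C@@]3(O)[C@H]2CCCC3(C)C)c1OC | intermediate
28 | 3-{[(1S,2S,4aR,8aS)-4a-hydroxy-1,2,5,5-tetramethyldecahydronaphthalen-1-yl]methyl}-2,5-dimethoxycyclohexa-2,5-diene-1,4-dione | COC1=CC(=O)C(OC)=C(C[C@@]2(C)[C@@H](C)CC[C@@]3(O)[C@H]2CCCC3(C)C)C1=O | intermediate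
29 | 2-hydroxy-3-{[(1S,2S,4aR,8aS)-4a-hydroxy-1,2,5,5-tetramethyldecahydronaphthalen-1-yl]methyl}-5-methoxycyclohexa-2,5-diene-1,4-dione | COC1=CC(=O)C(O)=C(C[C@@]2(C)[C@@H](C)CC[C@@]3(O)[C@H]2CCCC3(C)C)C1=O | target

**Step count and risks**
Total: 16 steps. Longest linear sequence: 15 steps (steps 1 and 3–16; step 2 is a one-step branch).

Steps most likely to fail:

1. Step 8 (proposed new method). The alkene may be too weakly nucleophilic for the chelated pyrone. The reaction may turn stepwise, with proton loss from the C9 cation (ene-type product) or loss of the Z geometry. The tether may sit endo and give the cis-fused isomer. Face selectivity may be low, or the arene may be oxidised by single-electron transfer to divalent copper. Fallback, from 18: the uncatalysed or ZnBr2-promoted [4+2] cycloaddition under about 12 kbar in CH2Cl2 at room temperature, a known way to add unactivated alkenes to methyl 2-oxo-2H-pyran-3-carboxylates without CO2 loss, should give the racemic adduct, that is 19 together with the mirror-image adduct ent-19 F1. Preparative chromatography on a chiral stationary phase then separates the two, and the route is rejoined at 19.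

2. Step 7. The methoxide liberated in the annulation may open the electrophilic pyrone ring, or the hindered enolate adduct may fail to lactonise. Fallback, from 15: Claisen formylation (HCO2Et, NaH, Et2O) should give the β-keto aldehyde F2 (present as its hydroxymethylene enol). Knoevenagel condensation of it with dimethyl malonate (piperidinium acetate, PhH, reflux, water removal) gives 17, which lactonises in the same flask; the route is rejoined at 18, and no alkoxide is present at any time.

3. Step 16. Hydroxide may attack the other methoxy-bearing carbon, or both, giving the regioisomer or the dihydroxyquinone. Fallback, from 28: exhaustive hydrolysis (aq. NaOH, MeOH, 50 °C; then HCl) should give the 2,5-dihydroxyquinone F3. Acid-catalysed mono-methylation in methanol (cat. HCl, rt) etherifies only the vinylogous acid remote from the alkyl group, a known selectivity of 3-alkyl-2,5-dihydroxybenzoquinones, and returns to the route at 29.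

**Further compounds**
F1 | step 8 | ent-19, mirror image of the tricyclic lactone ester | COc1cc(OC)c(OC)c(C[C@]2(C)[C@]5(C(=O)OC)C(=O)O[C@@]3(C=C5)[C@@H]2CCCC3(C)C)c1OC
F2 | step 7 | (8Z)-4,4,9-trimethyl-3-oxo-10-(2,3,5,6-tetramethoxyphenyl)dec-8-enal | O=CCC(=O)C(C)(C)CCC/C=C(/C)Cc1c(OC)c(OC)cc(OC)c1OC
F3 | step 16 | 2,5-dihydroxy-3-{[(1S,2S,4aR,8aS)-4a-hydroxy-1,2,5,5-tetramethyldecahydronaphthalen-1-yl]methyl}cyclohexa-2,5-diene-1,4-dione | OC1=CC(=O)C(O)=C(C[C@@]2(C)[C@@H](C)CC[C@@]3(O)[C@H]2CCCC3(C)C)C1=O
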